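If you want to know what stands in this flask at the end, first ask how fast L takes up Z.

| flask | X | L | remark | time |
|---|---|---|---|---|
| midnight | 0.0020 M | 1.5 mM | run made earlier |  |
| dawn | 0.0020 M | 3.3 mM | run made earlier |  |
| spring | 0.0030 M | 2.2 mM | run made earlier |  |
| flask | 0.0020 M | 2.20 mM |  | 15 min |

| run | time / min | Z / % | G / % |
|---|---|---|---|
| midnight | 1.00 | 21.0 | 21.8 |
| midnight | 2.00 | 28.2 | 30.4 |
| midnight | 5.00 | 34.6 | 39.3 |
| midnight | 12.0 | 36.3 | 43.9 |
| dawn | 3.00 | 41.5 | 35.6 |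
| dawn | 6.00 | 37.7 | 36.4 |
| dawn | 10.0 | 31.8 | 37.1 |
| dawn | 12.0 | 28.6 | 35.9 |
| spring | 1.50 | 27.7 | 31.4 |
| spring | 4.00 | 33.7 | 41.7 |
| spring | 8.00 | 35.7 | 44.9 |
| spring | 12.0 | 37.0 | 44.9 |

(readings scatter by 0.5 percentage points)

- a species is counted by the X in it: one G counts as two
- what may be going on: X + L <-> D + Q; X + L -> Z + Q; L + D -> E + Q; L + Z -> E + Q; X + D -> G

1. concentration of Z at 15 min, in M
2. concentration of G at 15 min, in M
3. concentration of E at 15 min, in M
4. concentration of Q at 15 min, in M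

Each Q marks one L used, and G counts double in the percentages. In the dawn run, G reads 35.6 % at 3.00 min and 35.9 % at 12.0 min, so I neglect X and D over that stretch and reckon a mean L of 1.07 mM. Dividing the fall of ln Z per minute by that L gives 0.642 M⁻¹ s⁻¹, the Z loss constant. Times L, it is a pseudo-first-order rate for Z.

Late in the flask, I estimate L near the excess of its charge over X, 0.200 mM. That gives Z a half-life of 89.9 min, longer than the 15 min asked. So I place Z in the flask at the asked time between the midnight reading of 36.3 % at 12.0 min and the dawn reading of 41.5 % at 3.00 min.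

The forecast reads from the dawn run that “Z decays at about 0.041/min with about 1 mM L left”, and it gives Z 7.400 × 10⁻⁴ M, G 4.100 × 10⁻⁴ M, E 4.200 × 10⁻⁴ M and Q 0.00198 M.

The flask gives Z 7.41 × 10⁻⁴ M, G 4.33 × 10⁻⁴ M, E 3.58 × 10⁻⁴ M and Q 0.00189 M. The forecast's E is too high by a factor of 1.17, while its other three values lie within the tolerance.

    X + L ⇌ D + Q (K = 0.830, k = 3.13 M⁻¹ s⁻¹)
    X + L → Z + Q (k = 4.66 M⁻¹ s⁻¹)
    L + D → E + Q (k = 7.17 M⁻¹ s⁻¹)
    L + Z → E + Q (k = 0.681 M⁻¹ s⁻¹)
    X + D → G (k = 43.7 M⁻¹ s⁻¹)

In the flask at 15.0 min, Z is made at 0.289 of the rate at which it is used up, and it slips from 39.3 % at 7.50 min to 37.0 %. With L at 14.0 % of its charge, the Z loss constant gives a half-life of 58.6 min, longer than the time asked. In a neighbour flask charged with 0.0088 M of L, 61.7 % of that L remains at 15.0 min. The same constant gives a half-life of 3.31 min there, and Z stands at 1.79 %.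

Readings and results come from a simulation with made-up constants, and the scatter is random.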